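**Retrosynthetic overview**

1. The (2S)-flavanone is cut at both aryl bonds of ring C, O1–C8a and C4–C4a. This gives a ring-A aryne (C4a≡C8a) and an (S)-3-aryl-3-oxypropanoyl unit that already carries ring B and the C2 stereocentre.
2. Enabling feature: in ring A the C5 oxygen flanks C4a while C8 next to C8a bears only H. The resulting 3-alkoxyaryne is polarised for O-attack at C8a and leaves the carbanion at C4a. O1 and C4 are 1,3-related through C2–C3, so that carbanion closes ring C as a six-membered ring. The ring-A phenol precursor is symmetric (C6 geranyl between the C5 and C7 oxygens), so its ortho-silylation is unambiguous.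
3. Aryne precursor from resorcinol: MOM protection, directed metalation/geranylation, iridium C–H borylation/oxidation, carbamate-directed ortho-silylation, triflation.
4. Oxy-acyl partner from methyl 3-hydroxy-4,5-dimethoxybenzoate: MOM protection, Claisen condensation to a β-keto Weinreb amide, Noyori transfer hydrogenation (sets C2), O-silylation.
5. Rings A and B are bought as benzene rings; ring C is the only ring formed, in the key step, and one acidic MOM removal ends the route.

Key step: step 11

Remark on the chemistry: "geranyl" means (2E)-3,7-dimethylocta-2,6-dien-1-yl throughout; all three phenols are carried as methoxymethyl (MOM) ethers; resorcinol, geranyl bromide, methyl 3-hydroxy-4,5-dimethoxybenzoate and N-methoxy-N-methylacetamide are taken as commercial.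

**Route**

Step 1
Reactants: 1 resorcinol
Product: 2 1,3-bis(methoxymethoxy)benzene
Conditions: NaH, MOMCl, DMF, 0 °C to rt
Reagents that add atoms: chloromethyl methyl ether, COCCl
Why: Williamson etherification of the bis-phenoxide should give the bis-MOM ether, whose acetal oxygens later direct the metalation.

Step 2
Reactants: 2 1,3-bis(methoxymethoxy)benzene; 3 geranyl bromide
Product: 5 2-geranyl-1,3-bis(methoxymethoxy)benzene, via aryllithium 4 (not isolated)
Conditions: n-BuLi, THF, 0 °C to rt; then CuBr·SMe2 (10 mol %), 3, −78 °C to rt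
Reagents that add atoms: none
Why: Directed ortho-metalation occurs at the C–H flanked by both MOM ethers, and copper-mediated SN2 coupling of the aryllithium with the primary allylic bromide should give the linear geranyl arene with the (E)-alkene untouched.

Step 3
Reactants: 5 2-geranyl-1,3-bis(methoxymethoxy)benzene
Product: 7 4-geranyl-3,5-bis(methoxymethoxy)phenol, via aryl boronate 6 (not isolated)
Conditions: [Ir(OMe)(cod)]2 (1.5 mol %), 4,4'-di-tert-butyl-2,2'-bipyridine (3 mol %), B2pin2, THF, 60 °C; then aq. NaOH, H2O2, 0 °C to rt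
Reagents that add atoms: hydrogen peroxide, OO (phenol oxygen); bis(pinacolato)diboron, CC1(C)OB(OC1(C)C)B1OC(C)(C)C(C)(C)O1 (boryl group of intermediate 6 only)
Why: Iridium-catalysed aromatic C–H borylation is sterically governed and should select the only ring C–H without an ortho substituent (para to the geranyl group), and basic peroxide, to which the trisubstituted alkenes are inert, then oxidises the C–B bond to the symmetric phenol.

Step 4
Reactants: 7 4-geranyl-3,5-bis(methoxymethoxy)phenol
Product: 8 4-geranyl-3,5-bis(methoxymethoxy)phenyl N-(propan-2-yl)carbamate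
Conditions: i-PrNCO, Et3N (0.2 equiv), CH2Cl2, rt
Reagents that add atoms: isopropyl isocyanate, CC(C)N=C=O
Why: Base-catalysed addition of the phenol to the isocyanate should give the secondary carbamate, a strong ortho-directing group that is later removed under mild base.

Step 5
Reactants: 8 4-geranyl-3,5-bis(methoxymethoxy)phenyl N-(propan-2-yl)carbamate
Product: 12 4-geranyl-3,5-bis(methoxymethoxy)-2-(trimethylsilyl)phenyl N-(propan-2-yl)carbamate, via N-silyl carbamate 9 (not isolated), via ortho-lithiated carbamate 10 (not isolated), via bis-silyl carbamate 11 (not isolated)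
Conditions: TMSOTf, TMEDA, Et2O, 0 °C to rt; then n-BuLi (2.2 equiv), TMEDA, −78 °C; then TMSCl, −78 °C to rt; then sat. aq. NH4Cl
Reagents that add atoms: chlorotrimethylsilane, C[Si](C)(C)Cl (aryl silyl group); trimethylsilyl trifluoromethanesulfonate, C[Si](C)(C)OS(=O)(=O)C(F)(F)F (N-silyl group of 9 to 11 only)
Why: In situ N-silylation masks the carbamate N–H so that directed ortho-metalation occurs at the C–H between the carbamate and a MOM ether (the two candidates are equivalent by symmetry), and C-silylation followed by aqueous loss of the N-silyl group should give the ortho-silyl carbamate.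

Step 6
Reactants: 12 4-geranyl-3,5-bis(methoxymethoxy)-2-(trimethylsilyl)phenyl N-(propan-2-yl)carbamate
Product: 14 4-geranyl-3,5-bis(methoxymethoxy)-2-(trimethylsilyl)phenyl trifluoromethanesulfonate, via silyl phenol 13 (not isolated)
Conditions: DBU, Et2NH, MeCN, 40 °C; then PhNTf2, rt
Reagents that add atoms: N-phenylbis(trifluoromethanesulfonimide), O=S(=O)(N(c1ccccc1)S(=O)(=O)C(F)(F)F)C(F)(F)F
Why: E1cB cleavage of the secondary carbamate by DBU, with diethylamine trapping the isocyanate, frees the hindered phenoxide, which the mild triflyl donor O-sulfonylates in the same flask to give the o-silylaryl triflate aryne precursor.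

Step 7
Reactants: 15 methyl 3-hydroxy-4,5-dimethoxybenzoate
Product: 16 methyl 3,4-dimethoxy-5-(methoxymethoxy)benzoate
Conditions: NaH, MOMCl, DMF, 0 °C to rt
Reagents that add atoms: chloromethyl methyl ether, COCCl
Why: Williamson etherification of the phenoxide should protect the ring-B phenol as the same acetal used on ring A, so that one final step frees all three phenols.

Step 8
Reactants: 16 methyl 3,4-dimethoxy-5-(methoxymethoxy)benzoate; 17 N-methoxy-N-methylacetamide
Product: 19 3-[3,4-dimethoxy-5-(methoxymethoxy)phenyl]-N-methoxy-N-methyl-3-oxopropanamide, via lithium enolate 18 (not isolated)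
Conditions: LiN(i-Pr)2 (2.2 equiv), 17 (2.2 equiv), THF, −78 °C; then 16, −78 to −20 °C; then aq. NH4Cl
Reagents that add atoms: none
Why: Crossed Claisen condensation of the non-enolisable aryl ester with the preformed amide enolate should give the β-keto Weinreb amide, which is protected from over-addition as its own enolate.

Step 9
Reactants: 19 3-[3,4-dimethoxy-5-(methoxymethoxy)phenyl]-N-methoxy-N-methyl-3-oxopropanamide
Product: 20 (3S)-3-[3,4-dimethoxy-5-(methoxymethoxy)phenyl]-3-hydroxy-N-methoxy-N-methylpropanamide
Conditions: RuCl(p-cymene)[(S,S)-TsDPEN] (1 mol %), HCO2H/Et3N (1:1), DMF, 40 °C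
Reagents that add atoms: none
Why: Noyori asymmetric transfer hydrogenation of the aryl ketone through the concerted Ru–H/N–H transition state with the (S,S)-ligand should deliver hydride to the Re face (the sense that converts acetophenone into (S)-1-phenylethanol) and so set the (S)-carbinol that becomes C2.

Step 10
Reactants: 20 (3S)-3-[3,4-dimethoxy-5-(methoxymethoxy)phenyl]-3-hydroxy-N-methoxy-N-methylpropanamide
Product: 21 (3S)-3-[3,4-dimethoxy-5-(methoxymethoxy)phenyl]-N-methoxy-N-methyl-3-[(trimethylsilyl)oxy]propanamide
Conditions: N-(trimethylsilyl)imidazole, CH2Cl2, rt; non-aqueous work-up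
Reagents that add atoms: N-(trimethylsilyl)imidazole, C[Si](C)(C)n1ccnc1
Why: Silyl transfer to the secondary alcohol under neutral conditions should give the labile trimethylsilyl ether without touching the stereocentre, removing the only O–H from the coupling partner.

Step 11
Reactants: 21 (3S)-3-[3,4-dimethoxy-5-(methoxymethoxy)phenyl]-N-methoxy-N-methyl-3-[(trimethylsilyl)oxy]propanamide; 14 4-geranyl-3,5-bis(methoxymethoxy)-2-(trimethylsilyl)phenyl trifluoromethanesulfonate
Product: 26 (2S)-2-[3,4-dimethoxy-5-(methoxymethoxy)phenyl]-6-geranyl-5,7-bis(methoxymethoxy)chroman-4-one, via cesium alkoxide 22 (not isolated), via aryne 23 (not isolated), via aryl cesium species 24 (not isolated), via hemiaminal alkoxide 25 (not isolated)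
Conditions: 14 (1.2 equiv), CsF (4 equiv), 18-crown-6, THF, 0 °C to rt; then AcOH, H2O, 0 °C
Reagents that add atoms: none
Why: Proposed new method: fluoride cleaves the O–SiMe3 bond of 21 and the C–SiMe3 bond of 14 in the same flask, so the cesium alkoxide 22 and the 3-alkoxyaryne 23 meet with no O–H present; the alkoxide oxygen adds to the aryne carbon remote from the flanking methoxymethoxy group, the aryl anion 24 then lies between the new ether oxygen and that methoxymethoxy group and attacks the Weinreb amide carbonyl to give the tetrahedral adduct 25, which is stable to base and releases ketone 26 only on the acetic acid quench. The closest known reaction types are the fluoride-mediated annulation of arynes with salicylate esters to xanthones (phenoxide addition, then acyl capture of the aryl anion) and the insertion of arynes into amide N–C(O) bonds; an aliphatic alkoxide carrying a tethered Weinreb amide has not been used in this way. Ring C is closed as a six-membered ring by 6-exo-trig addition of the aryl anion to the amide carbonyl after the intermolecular O-arylation, a formal [4+2] annulation of the O–C–C–C(=O) unit onto the aryne. No lasting stereocentre is created: C2 comes from 21 and is retained because its C–O bond is never broken, and the hemiaminal carbon of 25 is lost on work-up. The step needs O-attack at the aryne carbon meta to the alkoxy group, which the inductive distortion of the 3-alkoxyaryne secures and the unhindered C–H neighbour on the other side reinforces, and it needs acyl capture in preference to proton capture, which the silyl ether (no O–H), the weakly acidic amide α-hydrogens and the six-membered transition state secure. Holding the product as adduct 25 keeps the base-sensitive β-aryloxy ketone from forming until the medium is acidic, so ring opening to the chalcone and loss of the C2 configuration should be avoided.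

Step 12
Reactants: 26 (2S)-2-[3,4-dimethoxy-5-(methoxymethoxy)phenyl]-6-geranyl-5,7-bis(methoxymethoxy)chroman-4-one
Product: 27 (2S)-6-geranyl-5,7-dihydroxy-2-(3-hydroxy-4,5-dimethoxyphenyl)chroman-4-one (CNP0228243.1)
Conditions: HCl (3 M in MeOH), 40 °C
Reagents that add atoms: none
Why: Acid-catalysed acetal exchange with methanol removes the three MOM ethers (the C5 ether fastest, assisted by the C4 carbonyl) under conditions mild enough that the geranyl alkenes and the C2 stereocentre, which is labile mainly to base, should survive.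

**Compound list**

1 | resorcinol | Oc1cccc(O)c1 | starting material
2 | 1,3-bis(methoxymethoxy)benzene | COCOc1cccc(OCOC)c1 | intermediate
3 | geranyl bromide, (2E)-1-bromo-3,7-dimethylocta-2,6-diene | BrC/C=C(\C)CCC=C(C)C | starting material
4 | 2,6-bis(methoxymethoxy)phenyllithium (formed in the flask) | [Li]c1c(OCOC)cccc1OCOC | intermediate
5 | 2-geranyl-1,3-bis(methoxymethoxy)benzene | COCOc1cccc(OCOC)c1C/C=C(\C)CCC=C(C)C | intermediate
6 | 2-[4-geranyl-3,5-bis(methoxymethoxy)phenyl]-4,4,5,5-tetramethyl-1,3,2-dioxaborolane (formed in the flask) | COCOc1cc(B2OC(C)(C)C(C)(C)O2)cc(OCOC)c1C/C=C(\C)CCC=C(C)C | intermediate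
7 | 4-geranyl-3,5-bis(methoxymethoxy)phenol | COCOc1cc(O)cc(OCOC)c1C/C=C(\C)CCC=C(C)C | intermediate
8 | 4-geranyl-3,5-bis(methoxymethoxy)phenyl N-(propan-2-yl)carbamate | COCOc1cc(OC(=O)NC(C)C)cc(OCOC)c1C/C=C(\C)CCC=C(C)C | intermediate
9 | N-(trimethylsilyl) derivative of 8 (formed in the flask) | COCOc1cc(OC(=O)N(C(C)C)[Si](C)(C)C)cc(OCOC)c1C/C=C(\C)CCC=C(C)C | intermediate
10 | 2-lithio derivative of 9 (formed in the flask) | COCOc1cc(OC(=O)N(C(C)C)[Si](C)(C)C)c([Li])c(OCOC)c1C/C=C(\C)CCC=C(C)C | intermediate
11 | 2-(trimethylsilyl) derivative of 9 (formed in the flask) | COCOc1cc(OC(=O)N(C(C)C)[Si](C)(C)C)c([Si](C)(C)C)c(OCOC)c1C/C=C(\C)CCC=C(C)C | intermediate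
12 | 4-geranyl-3,5-bis(methoxymethoxy)-2-(trimethylsilyl)phenyl N-(propan-2-yl)carbamate | COCOc1cc(OC(=O)NC(C)C)c([Si](C)(C)C)c(OCOC)c1C/C=C(\C)CCC=C(C)C | intermediate
13 | 4-geranyl-3,5-bis(methoxymethoxy)-2-(trimethylsilyl)phenol (formed in the flask) | COCOc1cc(O)c([Si](C)(C)C)c(OCOC)c1C/C=C(\C)CCC=C(C)C | intermediate
14 | 4-geranyl-3,5-bis(methoxymethoxy)-2-(trimethylsilyl)phenyl trifluoromethanesulfonate | COCOc1cc(OS(=O)(=O)C(F)(F)F)c([Si](C)(C)C)c(OCOC)c1C/C=C(\C)CCC=C(C)C | intermediate
15 | methyl 3-hydroxy-4,5-dimethoxybenzoate | COC(=O)c1cc(O)c(OC)c(OC)c1 | starting material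
16 | methyl 3,4-dimethoxy-5-(methoxymethoxy)benzoate | COCOc1cc(C(=O)OC)cc(OC)c1OC | intermediate
17 | N-methoxy-N-methylacetamide | CC(=O)N(C)OC | starting material
18 | lithium enolate of 17 (formed in the flask) | C=C([O-])N(C)OC.[Li+] | intermediate
19 | 3-[3,4-dimethoxy-5-(methoxymethoxy)phenyl]-N-methoxy-N-methyl-3-oxopropanamide | COCOc1cc(C(=O)CC(=O)N(C)OC)cc(OC)c1OC | intermediate
20 | (3S)-3-[3,4-dimethoxy-5-(methoxymethoxy)phenyl]-3-hydroxy-N-methoxy-N-methylpropanamide | COc1cc([C@@H](O)CC(=O)N(C)OC)cc(OCOC)c1OC | intermediate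
21 | (3S)-3-[3,4-dimethoxy-5-(methoxymethoxy)phenyl]-N-methoxy-N-methyl-3-[(trimethylsilyl)oxy]propanamide | COc1cc([C@@H](O[Si](C)(C)C)CC(=O)N(C)OC)cc(OCOC)c1OC | intermediate
22 | cesium (S)-alkoxide of 20 (formed in the flask) | COc1cc([C@@H]([O-])CC(=O)N(C)OC)cc(OCOC)c1OC.[Cs+] | intermediate
23 | 4-geranyl-3,5-bis(methoxymethoxy)-1,2-didehydrobenzene, the aryne (formed in the flask) | COCOC1=CC#CC(OCOC)=C1C/C=C(\C)CCC=C(C)C | intermediate
24 | ortho-cesiated (S)-aryl ether from 22 and 23 (formed in the flask) | COc1cc([C@@H](Oc2cc(OCOC)c(C/C=C(\C)CCC=C(C)C)c(OCOC)[c-]2)CC(=O)N(C)OC)cc(OCOC)c1OC.[Cs+] | intermediate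
25 | cesium (2S)-4-[methoxy(methyl)amino]chroman-4-olate adduct, mixture at the hemiaminal carbon (formed in the flask) | COc1cc([C@@H]2CC([O-])(N(C)OC)c3c(cc(OCOC)c(C/C=C(\C)CCC=C(C)C)c3OCOC)O2)cc(OCOC)c1OC.[Cs+] | intermediate
26 | (2S)-2-[3,4-dimethoxy-5-(methoxymethoxy)phenyl]-6-geranyl-5,7-bis(methoxymethoxy)chroman-4-one | COc1cc([C@@H]2CC(=O)c3c(cc(OCOC)c(C/C=C(\C)CCC=C(C)C)c3OCOC)O2)cc(OCOC)c1OC | intermediate
27 | (2S)-6-geranyl-5,7-dihydroxy-2-(3-hydroxy-4,5-dimethoxyphenyl)chroman-4-one | COc1cc([C@@H]2CC(=O)c3c(cc(O)c(C/C=C(\C)CCC=C(C)C)c3O)O2)cc(O)c1OC | target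

**Step count and risks**

Total step count: 12. Longest linear sequence: 8 steps (steps 1 to 6, then 11 and 12, from resorcinol); the ring-B branch is 4 steps (7 to 10) before the coupling.

Steps most likely to fail:

1. Step 11 (proposed new method). The aryl anion may capture a proton (from adventitious water or from the amide α-position) faster than it adds to the amide, giving an uncyclised aryl ether, or β-elimination of the aryloxide may follow; the alkoxide may also be consumed by silyl or triflyl transfer before the aryne forms. Fallback with known reactions, setting out from 19 and 8 and returning at 26: ring C is closed at the O1–C2 bond instead, by an intramolecular Mitsunobu etherification. Ketone 19 would be reduced with the enantiomeric catalyst RuCl(p-cymene)[(R,R)-TsDPEN] under the conditions of step 9 to the (R)-hydroxy amide F1, which would be silylated (TBSCl, imidazole, DMF) to the (R)-tert-butyldimethylsilyl ether F2. Carbamate 8 would be N-silylated and ortho-lithiated exactly as in step 5 (through 9 to 10) and the aryllithium quenched at −78 °C with F2 to give the tetrahedral lithium adduct F3, which on aqueous NH4Cl work-up should give the aryl ketone F4. Et2NH/DBU (carbamate cleavage) followed by HF·pyridine (silyl ether cleavage) should give the 2-hydroxyaryl β-hydroxy ketone F5, and PPh3/DIAD in THF at 0 °C should close ring C by SN2 displacement at the benzylic carbinol with inversion, (R) to (2S), giving 26.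

2. Step 12. Under Brønsted acid the geranyl alkene may add the neighbouring C5 or C7 phenol to form a chroman ring, and reversible ring opening of the pyranone may erode the C2 configuration. Fallback setting out from 26 and returning at 27: the acetals would first be exchanged for silyl ethers without protic acid (TMSOTf, 2,2'-bipyridyl, CH2Cl2/MeCN, 0 °C) to give the tris(trimethylsilyl) ether F11, which is then hydrolysed by addition of water at neutral pH to 27.

3. Step 3. The iridium hydride and boryl species may hydroborate or isomerise the geranyl alkenes in competition with aromatic C–H borylation. Fallback setting out from 2 and returning at 7: the phenol oxygen is introduced before the alkenes are present. Borylation/oxidation of 2 under the conditions of step 3 would proceed through the aryl boronate F6 (not isolated) to 3,5-bis(methoxymethoxy)phenol F7, which would be silylated (TIPSCl, imidazole, DMF) to the triisopropylsilyl ether F8. The bulky silyl ether shields its flanking positions, so n-BuLi should metalate between the two MOM ethers to give aryllithium F9, and copper-mediated coupling with 3 as in step 2 should give the geranylated silyl ether F10; TBAF in THF then frees phenol 7.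

**Further compounds**

F1 | step 11 | (3R)-3-[3,4-dimethoxy-5-(methoxymethoxy)phenyl]-3-hydroxy-N-methoxy-N-methylpropanamide | COc1cc([C@H](O)CC(=O)N(C)OC)cc(OCOC)c1OC
F2 | step 11 | (3R)-3-[(tert-butyldimethylsilyl)oxy]-3-[3,4-dimethoxy-5-(methoxymethoxy)phenyl]-N-methoxy-N-methylpropanamide | COc1cc([C@H](O[Si](C)(C)C(C)(C)C)CC(=O)N(C)OC)cc(OCOC)c1OC
F3 | step 11 | tetrahedral lithium adduct of 10 with F2 (not isolated) | COc1cc([C@H](O[Si](C)(C)C(C)(C)C)CC([O-])(N(C)OC)c2c(OC(=O)N(C(C)C)[Si](C)(C)C)cc(OCOC)c(C/C=C(\C)CCC=C(C)C)c2OCOC)cc(OCOC)c1OC.[Li+]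
F4 | step 11 | 2-[(3R)-3-[(tert-butyldimethylsilyl)oxy]-3-[3,4-dimethoxy-5-(methoxymethoxy)phenyl]propanoyl]-4-geranyl-3,5-bis(methoxymethoxy)phenyl N-(propan-2-yl)carbamate | COc1cc([C@H](O[Si](C)(C)C(C)(C)C)CC(=O)c2c(OC(=O)NC(C)C)cc(OCOC)c(C/C=C(\C)CCC=C(C)C)c2OCOC)cc(OCOC)c1OC
F5 | step 11 | (3R)-3-[3,4-dimethoxy-5-(methoxymethoxy)phenyl]-1-[3-geranyl-6-hydroxy-2,4-bis(methoxymethoxy)phenyl]-3-hydroxypropan-1-one | COc1cc([C@H](O)CC(=O)c2c(O)cc(OCOC)c(C/C=C(\C)CCC=C(C)C)c2OCOC)cc(OCOC)c1OC
F6 | step 3 | 2-[3,5-bis(methoxymethoxy)phenyl]-4,4,5,5-tetramethyl-1,3,2-dioxaborolane (not isolated) | COCOc1cc(B2OC(C)(C)C(C)(C)O2)cc(OCOC)c1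
F7 | step 3 | 3,5-bis(methoxymethoxy)phenol | COCOc1cc(O)cc(OCOC)c1
F8 | step 3 | [3,5-bis(methoxymethoxy)phenoxy]tri(propan-2-yl)silane | COCOc1cc(O[Si](C(C)C)(C(C)C)C(C)C)cc(OCOC)c1
F9 | step 3 | 2,6-bis(methoxymethoxy)-4-[(triisopropylsilyl)oxy]phenyllithium (not isolated) | [Li]c1c(OCOC)cc(O[Si](C(C)C)(C(C)C)C(C)C)cc1OCOC
F10 | step 3 | [4-geranyl-3,5-bis(methoxymethoxy)phenoxy]tri(propan-2-yl)silane | COCOc1cc(O[Si](C(C)C)(C(C)C)C(C)C)cc(OCOC)c1C/C=C(\C)CCC=C(C)C
F11 | step 12 | (2S)-2-{3,4-dimethoxy-5-[(trimethylsilyl)oxy]phenyl}-6-geranyl-5,7-bis[(trimethylsilyl)oxy]chroman-4-one | COc1cc([C@@H]2CC(=O)c3c(cc(O[Si](C)(C)C)c(C/C=C(\C)CCC=C(C)C)c3O[Si](C)(C)C)O2)cc(O[Si](C)(C)C)c1OC
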